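**Plan**
1. Retrosynthesis: the two MOM ethers (5-OH, 3'-OH) come off last. Ring C is then cut at O1–C8a and C4–C4a in one stroke, giving a ring A aryne (C4a≡C8a) and an open C2–C3–C4 ester chain that already carries ring B and the (S)-carbinol.
2. Enabling feature: in ring A the ether oxygen O1 (on C8a) and the acyl carbon C4 (on C4a) sit on neighbouring carbons, and C4a is flanked by the C5 oxygen. A 3-oxygenated aryne takes an O-nucleophile at the carbon remote from that oxygen (C8a) and leaves the carbanion beside it (C4a), where the acyl group belongs.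
3. Forward, ring A: 5-methoxyresorcinol is taken by two directed lithiations (prenyl at C6, SiMe3 at C4a) to a 2-(trimethylsilyl)aryl triflate.
4. Forward, ring B: isovanillin is ortho-geranylated, extended to the β-keto ester, reduced and O-silylated.
5. Rings A and B are bought; ring C (the pyranone) is the only ring made, in the key step, by alkoxide addition to the aryne and 6-exo acyl capture.
6. Stereochemistry: C2 (S) is set by Ru-catalysed asymmetric transfer hydrogenation of the β-keto ester and no bond to it is made or broken afterwards; the E-alkene comes with geranyl bromide.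

Key step: step 13

Remark: the descriptor at C2 read from the SMILES is (S); prenyl bromide, geranyl bromide and the protecting-group reagents are taken as commercial.

**Step 1**
Reactants: 1 5-methoxybenzene-1,3-diol
Product: 2 3-methoxy-5-[(triisopropylsilyl)oxy]phenol
Conditions: iPr3SiCl (1.0 equiv), imidazole, DMF, 0 °C → rt; recovered 1 and bis-silyl ether recycled
Reagents that add atoms: chlorotriisopropylsilane, CC(C)[Si](Cl)(C(C)C)C(C)C
Why: Silyl ether formation on a symmetric diol with one equivalent of a bulky silyl chloride should give the mono-ether as the main fraction, and OSi(iPr)3 is a base-stable, non-directing cap for the oxygen that later becomes the triflate.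

**Step 2**
Reactants: 2 3-methoxy-5-[(triisopropylsilyl)oxy]phenol
Product: 3 [3-methoxy-5-(methoxymethoxy)phenoxy]triisopropylsilane
Conditions: MOMCl, iPr2NEt, CH2Cl2, 0 °C → rt
Reagents that add atoms: chloromethyl methyl ether, COCCl
Why: Williamson-type O-alkylation installs the MOM ether, which protects the future 5-OH and directs both lithiations that follow.

**Step 3**
Reactants: 3 [3-methoxy-5-(methoxymethoxy)phenoxy]triisopropylsilane
Product: 5 [3-methoxy-5-(methoxymethoxy)-4-(3-methylbut-2-en-1-yl)phenoxy]triisopropylsilane, via aryllithium 4 (not isolated)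
Conditions: n-BuLi, TMEDA, THF, 0 °C; CuBr·SMe2 (10 mol %), prenyl bromide, −78 °C → rt
Reagents that add atoms: 1-bromo-3-methylbut-2-ene, CC(C)=CCBr
Why: Directed ortho-metalation should occur at the only ring position flanked by two coordinating ethers (OMOM and OMe, the bulky silyl ether does not direct), and copper-catalysed SN2 allylation of the aryllithium gives the linear prenyl arene.

**Step 4**
Reactants: 5 [3-methoxy-5-(methoxymethoxy)-4-(3-methylbut-2-en-1-yl)phenoxy]triisopropylsilane
Product: 7 [5-methoxy-3-(methoxymethoxy)-4-(3-methylbut-2-en-1-yl)-2-(trimethylsilyl)phenoxy]triisopropylsilane, via aryllithium 6 (not isolated)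
Conditions: s-BuLi, TMEDA, THF, −78 °C; Me3SiCl, −78 °C → rt
Reagents that add atoms: chlorotrimethylsilane, C[Si](C)(C)Cl
Why: Directed ortho-metalation by OMOM, the only strong director with a free ortho position (the prenyl group holds it toward that C–H and pushes the OMe methyl over the other), should place lithium between OMOM and the silyl ether, and quenching at −78 °C forestalls O-to-C silyl migration and benzylic metalation.

**Step 5**
Reactants: 7 [5-methoxy-3-(methoxymethoxy)-4-(3-methylbut-2-en-1-yl)-2-(trimethylsilyl)phenoxy]triisopropylsilane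
Product: 8 5-methoxy-3-(methoxymethoxy)-4-(3-methylbut-2-en-1-yl)-2-(trimethylsilyl)phenol
Conditions: Bu4NF, AcOH (1:1, 1.05 equiv), THF, 0 °C
Reagents that add atoms: none
Why: Buffered fluoride desilylation cleaves the aryl O–Si bond far faster than the aryl C–SiMe3 bond, and the acetic acid keeps the medium from becoming basic enough for C-desilylation.

**Step 6**
Reactants: 8 5-methoxy-3-(methoxymethoxy)-4-(3-methylbut-2-en-1-yl)-2-(trimethylsilyl)phenol
Product: 9 5-methoxy-3-(methoxymethoxy)-4-(3-methylbut-2-en-1-yl)-2-(trimethylsilyl)phenyl trifluoromethanesulfonate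
Conditions: PhNTf2, Et3N, DMAP (cat.), CH2Cl2, rt
Reagents that add atoms: N-phenylbis(trifluoromethanesulfonimide), O=S(=O)(N(c1ccccc1)S(=O)(=O)C(F)(F)F)C(F)(F)F
Why: O-Sulfonylation by triflyl transfer under mild base leaves the MOM ether, the alkene and the acid-sensitive aryl–SiMe3 bond alone and completes the 2-silylaryl triflate aryne precursor.

**Step 7**
Reactants: 10 3-hydroxy-4-methoxybenzaldehyde (isovanillin)
Product: 11 4-methoxy-3-(methoxymethoxy)benzaldehyde
Conditions: MOMCl, iPr2NEt, CH2Cl2, 0 °C → rt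
Reagents that add atoms: chloromethyl methyl ether, COCCl
Why: Williamson-type O-alkylation masks the 3'-OH against later aryne O-arylation and provides the second director for lithiation at C2'.

**Step 8**
Reactants: 11 4-methoxy-3-(methoxymethoxy)benzaldehyde
Product: 15 2-[(2E)-3,7-dimethylocta-2,6-dien-1-yl]-4-methoxy-3-(methoxymethoxy)benzaldehyde, via lithium amino alkoxide 12 (not isolated), via ring-lithiated amino alkoxide 13 (not isolated), via geranylated amino alkoxide 14 (not isolated)
Conditions: LiN(Me)CH2CH2NMe2 (from the amine and n-BuLi), THF, −20 °C; n-BuLi, −20 °C; CuBr·SMe2 (10 mol %), geranyl bromide, −78 °C → rt; H2O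
Reagents that add atoms: geranyl bromide, BrC/C=C(\C)CCC=C(C)C
Why: In situ conversion of the aldehyde into a chelating lithium α-amino alkoxide allows cooperative directed ortho-metalation at the carbon between it and OMOM, copper-catalysed SN2 alkylation keeps the E-alkene, and water releases the aldehyde.

**Step 9**
Reactants: 15 2-[(2E)-3,7-dimethylocta-2,6-dien-1-yl]-4-methoxy-3-(methoxymethoxy)benzaldehyde
Product: 16 methyl (3RS)-3-{2-[(2E)-3,7-dimethylocta-2,6-dien-1-yl]-4-methoxy-3-(methoxymethoxy)phenyl}-3-hydroxypropanoate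
Conditions: MeOAc, LiN(iPr)2, THF, −78 °C; then 15; AcOH quench at −78 °C
Reagents that add atoms: methyl acetate, COC(C)=O
Why: Aldol addition of the lithium enolate of methyl acetate to the aldehyde is reliable at −78 °C, and the racemic carbinol does not matter because it is oxidised in the next step.

**Step 10**
Reactants: 16 methyl (3RS)-3-{2-[(2E)-3,7-dimethylocta-2,6-dien-1-yl]-4-methoxy-3-(methoxymethoxy)phenyl}-3-hydroxypropanoate
Product: 17 methyl 3-{2-[(2E)-3,7-dimethylocta-2,6-dien-1-yl]-4-methoxy-3-(methoxymethoxy)phenyl}-3-oxopropanoate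
Conditions: Dess–Martin periodinane, CH2Cl2, 0 °C → rt
Reagents that add atoms: none
Why: Dess–Martin oxidation converts the benzylic secondary alcohol into the β-keto ester under near-neutral conditions that spare the trisubstituted alkenes and the MOM ether.

**Step 11**
Reactants: 17 methyl 3-{2-[(2E)-3,7-dimethylocta-2,6-dien-1-yl]-4-methoxy-3-(methoxymethoxy)phenyl}-3-oxopropanoate
Product: 18 methyl (3S)-3-{2-[(2E)-3,7-dimethylocta-2,6-dien-1-yl]-4-methoxy-3-(methoxymethoxy)phenyl}-3-hydroxypropanoate
Conditions: RuCl[(S,S)-TsDPEN](p-cymene) (2 mol %), HCO2H/Et3N (5:2), DMF, 40 °C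
Reagents that add atoms: none
Why: Noyori–Ikariya asymmetric transfer hydrogenation of an aryl β-keto ester, in which the CH/π contact between the catalyst arene and the substrate aryl group fixes the ketone face, should give the (S)-carbinol with the (S,S)-ligand as for other aryl ketones, and isolated alkenes are not reduced.

**Step 12**
Reactants: 18 methyl (3S)-3-{2-[(2E)-3,7-dimethylocta-2,6-dien-1-yl]-4-methoxy-3-(methoxymethoxy)phenyl}-3-hydroxypropanoate
Product: 19 methyl (3S)-3-{2-[(2E)-3,7-dimethylocta-2,6-dien-1-yl]-4-methoxy-3-(methoxymethoxy)phenyl}-3-[(trimethylsilyl)oxy]propanoate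
Conditions: Me3SiCl, imidazole, CH2Cl2, 0 °C; filtration through Et3N-deactivated silica
Reagents that add atoms: chlorotrimethylsilane, C[Si](C)(C)Cl
Why: Silyl ether formation removes the only O–H of the fragment and turns the carbinol oxygen into an alkoxide that fluoride can release in the key step.

**Step 13**
Reactants: 9 5-methoxy-3-(methoxymethoxy)-4-(3-methylbut-2-en-1-yl)-2-(trimethylsilyl)phenyl trifluoromethanesulfonate; 19 methyl (3S)-3-{2-[(2E)-3,7-dimethylocta-2,6-dien-1-yl]-4-methoxy-3-(methoxymethoxy)phenyl}-3-[(trimethylsilyl)oxy]propanoate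
Product: 23 (2S)-2-{2-[(2E)-3,7-dimethylocta-2,6-dien-1-yl]-4-methoxy-3-(methoxymethoxy)phenyl}-7-methoxy-5-(methoxymethoxy)-6-(3-methylbut-2-en-1-yl)-2,3-dihydro-4H-chromen-4-one, via cesium alkoxide 20 (not isolated), via aryne 21 (not isolated), via arylcesium adduct 22 (not isolated)
Conditions: CsF (3 equiv), 18-crown-6 (0.3 equiv), THF, 25 °C; 9 (1.4 equiv) and 19 added together over 4 h
Reagents that add atoms: none
Why: Proposed new method: fluoride takes SiMe3 from C2 of 9 (loss of triflate gives aryne 21) and from the oxygen of 19 (alkoxide 20, no O–H present); 20 adds to the aryne carbon remote from the OMOM group, and the aryl anion 22 formed beside the OMOM group attacks the ester carbonyl and expels methoxide, which Me3SiF traps as MeOSiMe3 so that no strong base accumulates. The closest known reaction type is the aryne annulation of salicylate esters to xanthones (phenoxide addition to the aryne, then intramolecular acyl substitution by the aryl anion); new here is an aliphatic β-alkoxide, released from its silyl ether, as the O-nucleophile. Ring C closes by 6-exo-trig attack of the C4a carbanion on the ester carbonyl after the intermolecular O1–C8a bond has formed. No stereocenter is created: C2 enters with the (S) configuration of 19 and none of its four bonds is touched. The step needs regioselectivity (O at C8a, acyl at C4a), which the inductively withdrawing C5 oxygen should secure by polarising and distorting the aryne so that nucleophiles add at the distal carbon and the charge develops ortho to oxygen, and it needs acyl capture to outrun protonation, which the silyl ether should secure by keeping the medium aprotic with the ester tethered in reach. Slow co-addition keeps aryne and alkoxide at low concentration, which should limit retro-aldol of 20 and base-induced opening of the flavanone.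

**Step 14**
Reactants: 23 (2S)-2-{2-[(2E)-3,7-dimethylocta-2,6-dien-1-yl]-4-methoxy-3-(methoxymethoxy)phenyl}-7-methoxy-5-(methoxymethoxy)-6-(3-methylbut-2-en-1-yl)-2,3-dihydro-4H-chromen-4-one
Product: 24 (2S)-2-{2-[(2E)-3,7-dimethylocta-2,6-dien-1-yl]-3-hydroxy-4-methoxyphenyl}-5-hydroxy-7-methoxy-6-(3-methylbut-2-en-1-yl)-2,3-dihydro-4H-chromen-4-one
Conditions: 3 M aq. HCl, MeOH, 40 °C, short reaction time
Reagents that add atoms: none
Why: Acid-catalysed acetal cleavage in methanol removes both MOM ethers under conditions established for prenylated flavanones, where the hydrogen-bonded 5-OH is a poor nucleophile toward the prenyl alkene and C2 is not epimerised by dilute acid.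

**Compound list**
1 | 5-methoxybenzene-1,3-diol | COc1cc(O)cc(O)c1 | starting material
2 | 3-methoxy-5-[(triisopropylsilyl)oxy]phenol | COc1cc(O)cc(O[Si](C(C)C)(C(C)C)C(C)C)c1 | intermediate
3 | [3-methoxy-5-(methoxymethoxy)phenoxy]triisopropylsilane | COCOc1cc(OC)cc(O[Si](C(C)C)(C(C)C)C(C)C)c1 | intermediate
4 | {2-methoxy-6-(methoxymethoxy)-4-[(triisopropylsilyl)oxy]phenyl}lithium | COCOc1cc(O[Si](C(C)C)(C(C)C)C(C)C)cc(OC)c1[Li] | intermediate
5 | [3-methoxy-5-(methoxymethoxy)-4-(3-methylbut-2-en-1-yl)phenoxy]triisopropylsilane | COCOc1cc(O[Si](C(C)C)(C(C)C)C(C)C)cc(OC)c1CC=C(C)C | intermediate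
6 | {4-methoxy-2-(methoxymethoxy)-3-(3-methylbut-2-en-1-yl)-6-[(triisopropylsilyl)oxy]phenyl}lithium | COCOc1c([Li])c(O[Si](C(C)C)(C(C)C)C(C)C)cc(OC)c1CC=C(C)C | intermediate
7 | [5-methoxy-3-(methoxymethoxy)-4-(3-methylbut-2-en-1-yl)-2-(trimethylsilyl)phenoxy]triisopropylsilane | COCOc1c([Si](C)(C)C)c(O[Si](C(C)C)(C(C)C)C(C)C)cc(OC)c1CC=C(C)C | intermediate
8 | 5-methoxy-3-(methoxymethoxy)-4-(3-methylbut-2-en-1-yl)-2-(trimethylsilyl)phenol | COCOc1c([Si](C)(C)C)c(O)cc(OC)c1CC=C(C)C | intermediate
9 | 5-methoxy-3-(methoxymethoxy)-4-(3-methylbut-2-en-1-yl)-2-(trimethylsilyl)phenyl trifluoromethanesulfonate | COCOc1c([Si](C)(C)C)c(OS(=O)(=O)C(F)(F)F)cc(OC)c1CC=C(C)C | intermediate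
10 | 3-hydroxy-4-methoxybenzaldehyde (isovanillin) | COc1ccc(C=O)cc1O | starting material
11 | 4-methoxy-3-(methoxymethoxy)benzaldehyde | COCOc1cc(C=O)ccc1OC | intermediate
12 | lithium {[2-(dimethylamino)ethyl](methyl)amino}[4-methoxy-3-(methoxymethoxy)phenyl]methanolate | COCOc1cc(C(O[Li])N(C)CCN(C)C)ccc1OC | intermediate
13 | 2-lithio derivative of 12 (lithium between the amino alkoxide carbon and OMOM) | COCOc1c([Li])c(C(O[Li])N(C)CCN(C)C)ccc1OC | intermediate
14 | lithium {[2-(dimethylamino)ethyl](methyl)amino}{2-[(2E)-3,7-dimethylocta-2,6-dien-1-yl]-4-methoxy-3-(methoxymethoxy)phenyl}methanolate | COCOc1c(C/C=C(\C)CCC=C(C)C)c(C(O[Li])N(C)CCN(C)C)ccc1OC | intermediate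
15 | 2-[(2E)-3,7-dimethylocta-2,6-dien-1-yl]-4-methoxy-3-(methoxymethoxy)benzaldehyde | COCOc1c(C/C=C(\C)CCC=C(C)C)c(C=O)ccc1OC | intermediate
16 | methyl (3RS)-3-{2-[(2E)-3,7-dimethylocta-2,6-dien-1-yl]-4-methoxy-3-(methoxymethoxy)phenyl}-3-hydroxypropanoate | COCOc1c(C/C=C(\C)CCC=C(C)C)c(C(O)CC(=O)OC)ccc1OC | intermediate
17 | methyl 3-{2-[(2E)-3,7-dimethylocta-2,6-dien-1-yl]-4-methoxy-3-(methoxymethoxy)phenyl}-3-oxopropanoate | COCOc1c(C/C=C(\C)CCC=C(C)C)c(C(=O)CC(=O)OC)ccc1OC | intermediate
18 | methyl (3S)-3-{2-[(2E)-3,7-dimethylocta-2,6-dien-1-yl]-4-methoxy-3-(methoxymethoxy)phenyl}-3-hydroxypropanoate | COC(=O)C[C@H](O)c1ccc(OC)c(OCOC)c1C/C=C(\C)CCC=C(C)C | intermediate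
19 | methyl (3S)-3-{2-[(2E)-3,7-dimethylocta-2,6-dien-1-yl]-4-methoxy-3-(methoxymethoxy)phenyl}-3-[(trimethylsilyl)oxy]propanoate | COC(=O)C[C@H](O[Si](C)(C)C)c1ccc(OC)c(OCOC)c1C/C=C(\C)CCC=C(C)C | intermediate
20 | cesium alkoxide of 18 | COC(=O)C[C@H](O[Cs])c1ccc(OC)c(OCOC)c1C/C=C(\C)CCC=C(C)C | intermediate
21 | 5-methoxy-3-(methoxymethoxy)-4-(3-methylbut-2-en-1-yl)-1,2-didehydrobenzene (aryne) | COCOC1=C(CC=C(C)C)C(OC)=CC#C1 | intermediate
22 | arylcesium adduct: methyl (3S)-3-[2-cesio-5-methoxy-3-(methoxymethoxy)-4-(3-methylbut-2-en-1-yl)phenoxy]-3-{2-[(2E)-3,7-dimethylocta-2,6-dien-1-yl]-4-methoxy-3-(methoxymethoxy)phenyl}propanoate | COC(=O)C[C@H](Oc1cc(OC)c(CC=C(C)C)c(OCOC)c1[Cs])c1ccc(OC)c(OCOC)c1C/C=C(\C)CCC=C(C)C | intermediate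
23 | (2S)-2-{2-[(2E)-3,7-dimethylocta-2,6-dien-1-yl]-4-methoxy-3-(methoxymethoxy)phenyl}-7-methoxy-5-(methoxymethoxy)-6-(3-methylbut-2-en-1-yl)-2,3-dihydro-4H-chromen-4-one | COc1ccc([C@@H]2CC(=O)c3c(cc(OC)c(CC=C(C)C)c3OCOC)O2)c(C/C=C(\C)CCC=C(C)C)c1OCOC | intermediate
24 | (2S)-2-{2-[(2E)-3,7-dimethylocta-2,6-dien-1-yl]-3-hydroxy-4-methoxyphenyl}-5-hydroxy-7-methoxy-6-(3-methylbut-2-en-1-yl)-2,3-dihydro-4H-chromen-4-one | COc1ccc([C@@H]2CC(=O)c3c(cc(OC)c(CC=C(C)C)c3O)O2)c(C/C=C(\C)CCC=C(C)C)c1O | target

**Step count**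
Total: 14 steps. Longest linear sequence: 8 steps (steps 1–6, 13, 14; the ring B branch 7–12, 13, 14 is equally long).

**Steps most likely to fail**

Step 13. The aryl anion may be protonated before it captures the ester (open aryl ether), or the configuration may erode by retro-aldol of the alkoxide or base-induced opening of the flavanone. The fallback sets out from 15 and 9, uses known aryne chemistry without a preformed stereocenter, and rejoins the route at 23. Aldehyde 15 would be condensed with malonic acid (pyridine, piperidine, 90 °C, Knoevenagel–Doebner) to (2E)-3-{2-[(2E)-3,7-dimethylocta-2,6-dien-1-yl]-4-methoxy-3-(methoxymethoxy)phenyl}prop-2-enoic acid F1. F1 and 9 with CsF in THF at 125 °C (sealed tube) should undergo the known carboxylate O-arylation and acyl migration of arynes, with the same regiochemistry for the same reason, to give (2E)-1-[2-hydroxy-4-methoxy-6-(methoxymethoxy)-5-(3-methylbut-2-en-1-yl)phenyl]-3-{2-[(2E)-3,7-dimethylocta-2,6-dien-1-yl]-4-methoxy-3-(methoxymethoxy)phenyl}prop-2-en-1-one F2. NaOAc in EtOH at reflux would close F2 by oxa-Michael addition to the racemic flavanone F3. Kinetic resolution by transfer hydrogenation with RuCl[(R,R)-TsDPEN](p-cymene) and HCO2H/Et3N should reduce the (2R)-antipode to the cis-(2R,4R)-flavan-4-ol F4 and leave the (2S)-ketone 23, which is separated by chromatography.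

Step 4. Lithiation beside the bulky silyl ether may be slow, and deprotonation of the benzylic/allylic CH2 of the prenyl group or O-to-C silyl migration may compete. The fallback sets out from 5, delivers the silyl group with a stronger director at −78 °C, and rejoins the route at 8. Compound 5 would be desilylated (Bu4NF, AcOH, THF) to 3-methoxy-5-(methoxymethoxy)-4-(3-methylbut-2-en-1-yl)phenol F5 and carbamoylated (isopropyl isocyanate, Et3N, CH2Cl2) to the aryl N-isopropylcarbamate F6. After in situ N-silylation (Me3SiOTf, TMEDA), F6 would be lithiated with n-BuLi/TMEDA at −78 °C between the carbamate and OMOM oxygens and quenched with Me3SiCl to the 2-(trimethylsilyl)aryl N-isopropylcarbamate F7. Et2NH and DBU in MeCN at 40 °C would cleave the carbamate to phenol 8.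

Step 8. Ortho-lithiation of the amino alkoxide may be incomplete, or the allylic bromide may undergo Wurtz-type coupling instead of clean alkylation. The fallback sets out from 10, generates the aryl metal by halogen–lithium exchange on a stable acetal, and rejoins the route at 15. Isovanillin 10 would be brominated at C2 (Br2, NaOAc, AcOH, Fe powder cat.) to 2-bromo-3-hydroxy-4-methoxybenzaldehyde F8, acetalised (ethylene glycol, TsOH, toluene, Dean–Stark) to 2-bromo-3-(1,3-dioxolan-2-yl)-6-methoxyphenol F9 and protected (MOMCl, iPr2NEt) as 2-[2-bromo-4-methoxy-3-(methoxymethoxy)phenyl]-1,3-dioxolane F10. Bromine–lithium exchange (n-BuLi, THF, −78 °C), CuBr·SMe2 and geranyl bromide should give 2-{2-[(2E)-3,7-dimethylocta-2,6-dien-1-yl]-4-methoxy-3-(methoxymethoxy)phenyl}-1,3-dioxolane F11. Pyridinium p-toluenesulfonate in wet acetone at rt would release aldehyde 15 with the aryl MOM ether intact.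

**Further compounds**
F1 | step 13 | (2E)-3-{2-[(2E)-3,7-dimethylocta-2,6-dien-1-yl]-4-methoxy-3-(methoxymethoxy)phenyl}prop-2-enoic acid | OC(=O)/C=C/c1ccc(OC)c(OCOC)c1C/C=C(\C)CCC=C(C)C
F2 | step 13 | (2E)-1-[2-hydroxy-4-methoxy-6-(methoxymethoxy)-5-(3-methylbut-2-en-1-yl)phenyl]-3-{2-[(2E)-3,7-dimethylocta-2,6-dien-1-yl]-4-methoxy-3-(methoxymethoxy)phenyl}prop-2-en-1-one | COCOc1c(CC=C(C)C)c(OC)cc(O)c1C(=O)/C=C/c1ccc(OC)c(OCOC)c1C/C=C(\C)CCC=C(C)C
F3 | step 13 | racemic 2-{2-[(2E)-3,7-dimethylocta-2,6-dien-1-yl]-4-methoxy-3-(methoxymethoxy)phenyl}-7-methoxy-5-(methoxymethoxy)-6-(3-methylbut-2-en-1-yl)-2,3-dihydro-4H-chromen-4-one | COc1ccc(C2CC(=O)c3c(cc(OC)c(CC=C(C)C)c3OCOC)O2)c(C/C=C(\C)CCC=C(C)C)c1OCOC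
F4 | step 13 | (2R,4R)-2-{2-[(2E)-3,7-dimethylocta-2,6-dien-1-yl]-4-methoxy-3-(methoxymethoxy)phenyl}-7-methoxy-5-(methoxymethoxy)-6-(3-methylbut-2-en-1-yl)-3,4-dihydro-2H-chromen-4-ol | COc1ccc([C@H]2C[C@@H](O)c3c(cc(OC)c(CC=C(C)C)c3OCOC)O2)c(C/C=C(\C)CCC=C(C)C)c1OCOC
F5 | step 4 | 3-methoxy-5-(methoxymethoxy)-4-(3-methylbut-2-en-1-yl)phenol | COCOc1cc(O)cc(OC)c1CC=C(C)C
F6 | step 4 | 3-methoxy-5-(methoxymethoxy)-4-(3-methylbut-2-en-1-yl)phenyl N-isopropylcarbamate | COCOc1cc(OC(=O)NC(C)C)cc(OC)c1CC=C(C)C
F7 | step 4 | 5-methoxy-3-(methoxymethoxy)-4-(3-methylbut-2-en-1-yl)-2-(trimethylsilyl)phenyl N-isopropylcarbamate | COCOc1c([Si](C)(C)C)c(OC(=O)NC(C)C)cc(OC)c1CC=C(C)C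
F8 | step 8 | 2-bromo-3-hydroxy-4-methoxybenzaldehyde | COc1ccc(C=O)c(Br)c1O
F9 | step 8 | 2-bromo-3-(1,3-dioxolan-2-yl)-6-methoxyphenol | COc1ccc(C2OCCO2)c(Br)c1O
F10 | step 8 | 2-[2-bromo-4-methoxy-3-(methoxymethoxy)phenyl]-1,3-dioxolane | COCOc1c(Br)c(C2OCCO2)ccc1OC
F11 | step 8 | 2-{2-[(2E)-3,7-dimethylocta-2,6-dien-1-yl]-4-methoxy-3-(methoxymethoxy)phenyl}-1,3-dioxolane | COCOc1c(C/C=C(\C)CCC=C(C)C)c(C2OCCO2)ccc1OC
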